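**Retrosynthetic overview**

1. Last operations: fluoride frees the catechol from two triisopropylsilyl ethers; before that, the ArCH2–CH2Ar bridge at C6 of the chromene is made by B-alkyl Suzuki–Miyaura coupling of bromochromene 13 with the 9-BBN adduct of styrene 16.
2. Enabling feature: C2 of the pyran ring is a fully substituted ether carbon that carries both C3 of the C3=C4 olefin and a CH2–CH2–CH= arm, so O–C2, C3 and the first three side-chain carbons can be folded back into a 1-methylcyclopent-2-en-1-yl aryl ether with a vinyl group ortho on the benzene ring.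
3. Key disconnection: the C3=C4 bond of the pyran ring, formed by strain-releasing ring-opening/ring-closing metathesis of that cyclopentene (a ring absent from the target); the freed chain terminus is capped in the same flask by cross-metathesis with methacrolein to give the E-enal.
4. Styrenyl ether 9 comes from (S)-1-methylcyclopent-2-en-1-ol 5 by SNAr on 5-bromo-2-fluorobenzaldehyde and Wittig methylenation; 5 comes from geraniol by Sharpless epoxidation (sets the only stereocenter), reductive epoxide opening to (S)-linalool and ring-closing metathesis.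
5. Ring order: both benzene rings are bought; the temporary cyclopentene is closed in step 3; the pyran ring is closed in step 6 as the cyclopentene opens.

Key step: step 6

Assumption: (S)-(+)-linalool is taken not to be obtainable in dependable enantiomeric purity and is therefore made from geraniol; if it can be bought, steps 1 and 2 fall away.

**Route**

Step 1
Reactants: 1 geraniol ((2E)-3,7-dimethylocta-2,6-dien-1-ol)
Product: 2 (2S,3S)-2,3-epoxygeraniol ([(2S,3S)-3-methyl-3-(4-methylpent-3-en-1-yl)oxiran-2-yl]methanol)
Conditions: Ti(OiPr)4 (5 mol %), L-(+)-diethyl tartrate (6 mol %), anhydrous t-BuOOH, 4 Å molecular sieves, CH2Cl2, −20 °C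
Reagents that add atoms: tert-butyl hydroperoxide, CC(C)(C)OO
Why: Katsuki–Sharpless asymmetric epoxidation, in which the hydroxyl-bound Ti(OiPr)4/tartrate catalyst delivers oxygen to one face of the allylic olefin only, should set C2 and C3 as S,S (C3 is the future ring stereocenter) and leave the remote trisubstituted olefin untouched.

Step 2
Reactants: 2 (2S,3S)-2,3-epoxygeraniol
Product: 4 (S)-linalool ((3S)-3,7-dimethylocta-1,6-dien-3-ol), via epoxy iodide 3 (not isolated)
Conditions: PPh3, I2, imidazole, THF, 0 °C; then Zn dust, AcOH, EtOH, 23 °C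
Reagents that add atoms: none
Why: Garegg–Samuelsson (Appel-type) iodination of the primary alcohol followed by zinc insertion and reductive β-elimination that opens the epoxide should give the tertiary allylic alcohol, and since the C3–O bond is never broken the stereocenter is carried over as S.

Step 3
Reactants: 4 (S)-linalool
Product: 5 (1S)-1-methylcyclopent-2-en-1-ol
Conditions: second-generation Grubbs catalyst (H2IMes)(PCy3)Cl2Ru=CHPh (0.5 mol %), CH2Cl2 (1 M), 23 °C; ethyl vinyl ether quench; bulb-to-bulb distillation
Reagents that add atoms: none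
Why: Ring-closing metathesis between the vinyl group and the trisubstituted olefin of linalool is a fast five-membered ring closure driven by loss of volatile 2-methylpropene and does not touch the carbinol stereocenter.

Step 4
Reactants: 5 (1S)-1-methylcyclopent-2-en-1-ol; 6 5-bromo-2-fluorobenzaldehyde
Product: 8 5-bromo-2-{[(1S)-1-methylcyclopent-2-en-1-yl]oxy}benzaldehyde, via potassium alkoxide 7 (not isolated)
Conditions: KH (1.05 equiv), THF, 0 °C; then 6, THF/DMF, 0 → 23 °C
Reagents that add atoms: none
Why: Nucleophilic aromatic substitution (addition–elimination) at the C–F carbon activated by the ortho formyl group should give the hindered tertiary aryl ether with the alkoxide C–O bond and hence the stereocenter untouched, while the bromide, which lies meta to the formyl group, is not displaced.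

Step 5
Reactants: 8 5-bromo-2-{[(1S)-1-methylcyclopent-2-en-1-yl]oxy}benzaldehyde
Product: 9 4-bromo-2-ethenyl-1-{[(1S)-1-methylcyclopent-2-en-1-yl]oxy}benzene
Conditions: Ph3PCH3Br, KOtBu, THF, 0 °C
Reagents that add atoms: methyltriphenylphosphonium bromide, C[P+](c1ccccc1)(c1ccccc1)c1ccccc1.[Br-]
Why: Wittig methylenation of the non-enolisable aryl aldehyde with the unstabilised ylide proceeds at 0 °C, far below the temperature at which the tertiary allylic aryl ether could undergo Claisen rearrangement.

Step 6
Reactants: 9 4-bromo-2-ethenyl-1-{[(1S)-1-methylcyclopent-2-en-1-yl]oxy}benzene; 10 methacrolein (2-methylprop-2-enal)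
Product: 12 (2E)-5-[(2S)-6-bromo-2-methyl-2H-chromen-2-yl]-2-methylpent-2-enal, via butenylchromene 11 (not isolated)
Conditions: second-generation Hoveyda–Grubbs catalyst (H2IMes)Cl2Ru=CH(C6H4-2-OiPr) (5 mol %), ethylene (1 atm), CH2Cl2 (0.02 M), 22 °C; then argon purge, 10 (10 equiv), further catalyst (2.5 mol %), 40 °C
Reagents that add atoms: none
Why: Ring-opening/ring-closing metathesis followed in the same flask by cross-metathesis: the ruthenium alkylidene formed at the styrenyl vinyl group adds across the C2=C3 olefin of the cyclopentene and the metallacyclobutane cycloreverts, so that the five-membered ring opens as the C3=C4 bond of the pyran forms and the alkylidene left on the former ring carbon is capped by ethylene to give 11. The closest known reaction type is the ruthenium-catalysed rearrangement of styrenyl cycloalkenyl ethers to 2-substituted 2H-chromenes under ethylene, joined to the E-selective cross-metathesis of terminal olefins with methacrolein. The pyran ring closes by six-membered ring-closing metathesis onto the ring olefin, whereas the opposite orientation of addition would give an eight-membered ring and is not expected to compete. No new stereocenter is formed, because the quaternary carbon set in step 1 is a spectator whose four bonds are never broken, so its S configuration becomes that of C2 of the chromene. The driving forces are release of cyclopentene strain and formation of an aryl-conjugated endocyclic olefin that does not re-enter metathesis, ethylene and high dilution should suppress oligomers, and the E geometry of the enal is under thermodynamic control with the formyl group trans to the chain. The chemoselectivity needed in the second stage is secured because the chromene olefin is 1,2-disubstituted next to a quaternary carbon and the aryl bromide is inert to ruthenium alkylidenes.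

Step 7
Reactants: 12 (2E)-5-[(2S)-6-bromo-2-methyl-2H-chromen-2-yl]-2-methylpent-2-enal
Product: 13 (2E)-5-[(2S)-6-bromo-2-methyl-2H-chromen-2-yl]-2-methylpent-2-en-1-ol
Conditions: NaBH4, CeCl3·7H2O, MeOH, 0 °C
Reagents that add atoms: none
Why: Luche 1,2-reduction of the enal should give the allylic alcohol without conjugate reduction or change of olefin geometry and without touching the aryl bromide or the chromene.

Step 8
Reactants: 14 2,3-dihydroxybenzaldehyde
Product: 15 2,3-bis[(triisopropylsilyl)oxy]benzaldehyde
Conditions: iPr3SiOTf (2.4 equiv), 2,6-lutidine (3 equiv), CH2Cl2, 0 → 23 °C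
Reagents that add atoms: triisopropylsilyl trifluoromethanesulfonate, CC(C)[Si](OS(=O)(=O)C(F)(F)F)(C(C)C)C(C)C
Why: Silylation with the highly electrophilic silyl triflate and a hindered pyridine base should overcome the crowding of the catechol and install ethers that withstand the ylide of step 9 and the aqueous phosphate of step 10 yet are removed by fluoride at the end.

Step 9
Reactants: 15 2,3-bis[(triisopropylsilyl)oxy]benzaldehyde
Product: 16 1-ethenyl-2,3-bis[(triisopropylsilyl)oxy]benzene
Conditions: Ph3PCH3Br (1.3 equiv), KOtBu (1.2 equiv), THF, 0 °C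
Reagents that add atoms: methyltriphenylphosphonium bromide, C[P+](c1ccccc1)(c1ccccc1)c1ccccc1.[Br-]
Why: Wittig methylenation of the aryl aldehyde with a slight deficit of base relative to the phosphonium salt leaves no free alkoxide that could attack the aryl silyl ethers.

Step 10
Reactants: 13 (2E)-5-[(2S)-6-bromo-2-methyl-2H-chromen-2-yl]-2-methylpent-2-en-1-ol; 16 1-ethenyl-2,3-bis[(triisopropylsilyl)oxy]benzene
Product: 18 (2E)-5-[(2S)-6-(2-{2,3-bis[(triisopropylsilyl)oxy]phenyl}ethyl)-2-methyl-2H-chromen-2-yl]-2-methylpent-2-en-1-ol, via alkylborane 17 (not isolated)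
Conditions: 16 (1.3 equiv), 9-BBN (1.25 equiv), THF, 0 → 23 °C; then 13 (1.0 equiv), Pd(dppf)Cl2·CH2Cl2 (5 mol %), aq K3PO4 (3 M), DMF, 50 °C
Reagents that add atoms: none
Why: Anti-Markovnikov hydroboration of the styrene with 9-BBN followed by B-alkyl Suzuki–Miyaura coupling (oxidative addition of the aryl bromide to zerovalent palladium, base-assisted transmetalation of the primary alkyl group, reductive elimination) builds the CH2–CH2 bridge without any hydrogenation, so the chromene and side-chain olefins survive, and all B–H is consumed by the excess of 16 before the olefin-bearing bromide is added.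

Step 11
Reactants: 18 (2E)-5-[(2S)-6-(2-{2,3-bis[(triisopropylsilyl)oxy]phenyl}ethyl)-2-methyl-2H-chromen-2-yl]-2-methylpent-2-en-1-ol
Product: 19 3-(2-{(2S)-2-[(3E)-5-hydroxy-4-methylpent-3-en-1-yl]-2-methyl-2H-chromen-6-yl}ethyl)benzene-1,2-diol (CNP0267525.1)
Conditions: Bu4NF (2.5 equiv), AcOH (2.5 equiv), THF, 0 °C, argon
Reagents that add atoms: none
Why: Fluoride-mediated cleavage of the two aryl silyl ethers, buffered with acetic acid so that the air-sensitive catechol is never present as its anion, leaves the chromene, the allylic alcohol and the stereocenter untouched.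

**Compound list**

1 | geraniol, (2E)-3,7-dimethylocta-2,6-dien-1-ol | CC(C)=CCC/C(C)=C/CO | starting material
2 | (2S,3S)-2,3-epoxygeraniol, [(2S,3S)-3-methyl-3-(4-methylpent-3-en-1-yl)oxiran-2-yl]methanol | CC(C)=CCC[C@]1(C)O[C@H]1CO | intermediate
3 | (2S,3R)-3-(iodomethyl)-2-methyl-2-(4-methylpent-3-en-1-yl)oxirane | CC(C)=CCC[C@]1(C)O[C@H]1CI | intermediate
4 | (S)-linalool, (3S)-3,7-dimethylocta-1,6-dien-3-ol | C=C[C@@](C)(O)CCC=C(C)C | intermediate
5 | (1S)-1-methylcyclopent-2-en-1-ol | C[C@@]1(O)C=CCC1 | intermediate
6 | 5-bromo-2-fluorobenzaldehyde | O=Cc1cc(Br)ccc1F | starting material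
7 | potassium (1S)-1-methylcyclopent-2-en-1-olate | C[C@@]1([O-])C=CCC1.[K+] | intermediate
8 | 5-bromo-2-{[(1S)-1-methylcyclopent-2-en-1-yl]oxy}benzaldehyde | C[C@@]1(Oc2ccc(Br)cc2C=O)C=CCC1 | intermediate
9 | 4-bromo-2-ethenyl-1-{[(1S)-1-methylcyclopent-2-en-1-yl]oxy}benzene | C[C@@]1(Oc2ccc(Br)cc2C=C)C=CCC1 | intermediate
10 | methacrolein, 2-methylprop-2-enal | CC(=C)C=O | starting material
11 | (2S)-6-bromo-2-(but-3-en-1-yl)-2-methyl-2H-chromene | C=CCC[C@@]1(C)C=Cc2cc(Br)ccc2O1 | intermediate
12 | (2E)-5-[(2S)-6-bromo-2-methyl-2H-chromen-2-yl]-2-methylpent-2-enal | C/C(=C\CC[C@@]1(C)C=Cc2cc(Br)ccc2O1)C=O | intermediate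
13 | (2E)-5-[(2S)-6-bromo-2-methyl-2H-chromen-2-yl]-2-methylpent-2-en-1-ol | C/C(=C\CC[C@@]1(C)C=Cc2cc(Br)ccc2O1)CO | intermediate
14 | 2,3-dihydroxybenzaldehyde | O=Cc1cccc(O)c1O | starting material
15 | 2,3-bis[(triisopropylsilyl)oxy]benzaldehyde | O=Cc1cccc(O[Si](C(C)C)(C(C)C)C(C)C)c1O[Si](C(C)C)(C(C)C)C(C)C | intermediate
16 | 1-ethenyl-2,3-bis[(triisopropylsilyl)oxy]benzene | C=Cc1cccc(O[Si](C(C)C)(C(C)C)C(C)C)c1O[Si](C(C)C)(C(C)C)C(C)C | intermediate
17 | 9-(2-{2,3-bis[(triisopropylsilyl)oxy]phenyl}ethyl)-9-borabicyclo[3.3.1]nonane | CC(C)[Si](Oc1cccc(CCB2C3CCCC2CCC3)c1O[Si](C(C)C)(C(C)C)C(C)C)(C(C)C)C(C)C | intermediate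
18 | (2E)-5-[(2S)-6-(2-{2,3-bis[(triisopropylsilyl)oxy]phenyl}ethyl)-2-methyl-2H-chromen-2-yl]-2-methylpent-2-en-1-ol | C/C(=C\CC[C@@]1(C)C=Cc2cc(CCc3cccc(O[Si](C(C)C)(C(C)C)C(C)C)c3O[Si](C(C)C)(C(C)C)C(C)C)ccc2O1)CO | intermediate
19 | 3-(2-{(2S)-2-[(3E)-5-hydroxy-4-methylpent-3-en-1-yl]-2-methyl-2H-chromen-6-yl}ethyl)benzene-1,2-diol (CNP0267525.1) | C/C(=C\CC[C@@]1(C)C=Cc2cc(CCc3cccc(O)c3O)ccc2O1)CO | target

**Summary**

Total step count: 11. Longest linear sequence: 9 steps (steps 1–7, 10 and 11, from geraniol).

Steps most likely to fail: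

Step 6. The styrenyl ruthenium alkylidene may engage the hindered cyclopentene olefin next to the quaternary carbon too slowly, so that intermolecular metathesis through the styrene (oligomers) takes over, or the cross-metathesis may stop short of full conversion with erosion of the olefin geometry. The fallback keeps the same bond-forming event but gives up the temporary ring: it sets out from 4 and comes back at 13. Alcohol 4 would be deprotonated with KH to potassium (3S)-3,7-dimethylocta-1,6-dien-3-olate F1, which with 6 should give 5-bromo-2-{[(3S)-3,7-dimethylocta-1,6-dien-3-yl]oxy}benzaldehyde F2. Wittig methylenation would give 4-bromo-1-{[(3S)-3,7-dimethylocta-1,6-dien-3-yl]oxy}-2-ethenylbenzene F3. Plain ring-closing metathesis of the two monosubstituted olefins with first-generation Grubbs catalyst (PCy3)2Cl2Ru=CHPh, which engages the trisubstituted olefin only sluggishly, should give (2S)-6-bromo-2-methyl-2-(4-methylpent-3-en-1-yl)-2H-chromene F4. Allylic oxidation of the E-methyl group with catalytic SeO2 and t-BuOOH in CH2Cl2, with a NaBH4 work-up to return any over-oxidised enal 12, would deliver 13.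

Step 4. The tertiary alkoxide may add to the formyl group and consume the aldehyde by hydride transfer (Cannizzaro/Tishchenko-type pathways), or the product may lose the tertiary allylic ether by ionisation, before addition–elimination at the C–F carbon is complete. The fallback separates activation from the aldehyde: it sets out from 7 and comes back at 8. Alkoxide 7 would be treated with 5-bromo-2-fluorobenzonitrile (THF/DMF, 0 °C) to give 5-bromo-2-{[(1S)-1-methylcyclopent-2-en-1-yl]oxy}benzonitrile F5, whose nitrile cannot be attacked reversibly in the same way. Partial reduction with iBu2AlH in toluene at −78 °C and hydrolysis of the aldimine on wet silica with aqueous Rochelle salt would then give 8.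

Step 10. Transmetalation of the crowded alkylborane may be slow, so that protodeboronation, β-hydride elimination or base-induced loss of silyl groups compete with coupling. The fallback changes the nucleophile to an organozinc and removes the aqueous base: it sets out from 17 and comes back at 18. Borane 17 would be oxidised with NaBO3·4H2O to 2-{2,3-bis[(triisopropylsilyl)oxy]phenyl}ethan-1-ol F6 and converted with PPh3, I2 and imidazole into {[3-(2-iodoethyl)-1,2-phenylene]bis(oxy)}bis(triisopropylsilane) F7. Zinc insertion (Zn dust, LiCl, THF) would give (2-{2,3-bis[(triisopropylsilyl)oxy]phenyl}ethyl)zinc iodide F8. Negishi coupling of F8 with 13 (Pd(OAc)2, SPhos, THF, 23 °C), in which cross-coupling should outrun protonolysis by the free hydroxyl group, would give 18.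

Further compounds
F1 | step 6 | potassium (3S)-3,7-dimethylocta-1,6-dien-3-olate | C=C[C@@](C)([O-])CCC=C(C)C.[K+]
F2 | step 6 | 5-bromo-2-{[(3S)-3,7-dimethylocta-1,6-dien-3-yl]oxy}benzaldehyde | C=C[C@@](C)(Oc1ccc(Br)cc1C=O)CCC=C(C)C
F3 | step 6 | 4-bromo-1-{[(3S)-3,7-dimethylocta-1,6-dien-3-yl]oxy}-2-ethenylbenzene | C=C[C@@](C)(Oc1ccc(Br)cc1C=C)CCC=C(C)C
F4 | step 6 | (2S)-6-bromo-2-methyl-2-(4-methylpent-3-en-1-yl)-2H-chromene | CC(C)=CCC[C@@]1(C)C=Cc2cc(Br)ccc2O1
F5 | step 4 | 5-bromo-2-{[(1S)-1-methylcyclopent-2-en-1-yl]oxy}benzonitrile | C[C@@]1(Oc2ccc(Br)cc2C#N)C=CCC1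
F6 | step 10 | 2-{2,3-bis[(triisopropylsilyl)oxy]phenyl}ethan-1-ol | OCCc1cccc(O[Si](C(C)C)(C(C)C)C(C)C)c1O[Si](C(C)C)(C(C)C)C(C)C
F7 | step 10 | {[3-(2-iodoethyl)-1,2-phenylene]bis(oxy)}bis(triisopropylsilane) | ICCc1cccc(O[Si](C(C)C)(C(C)C)C(C)C)c1O[Si](C(C)C)(C(C)C)C(C)C
F8 | step 10 | (2-{2,3-bis[(triisopropylsilyl)oxy]phenyl}ethyl)zinc iodide | I[Zn]CCc1cccc(O[Si](C(C)C)(C(C)C)C(C)C)c1O[Si](C(C)C)(C(C)C)C(C)C
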